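Ring C is built, not coupled. In ring C, C1 carries the ether oxygen to ring B, C2 carries ring D, and C3 and C5 carry hydroxyls. The unit ring D–C2≡C1–O–ring B is therefore an aryl(aryloxy)acetylene, and C3–C6 with both oxygens correspond to 3-ethoxycyclobutenone. A thermal Danheiser benzannulation joins the two: the ynol ether captures the vinylketene released by the cyclobutenone, and ring C appears in one operation as a phenol with the hindered biaryl bond and the doubly ortho-flanked diaryl ether in place. The precursor is a linear alkyne whose oxygen bears the preassembled ring A–O–ring B unit (SNAr, Dakin oxidations) and whose carbon bears 2,4,6-trimethoxyphenyl (ring D).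

Key step: step 8

Remark: ring C is numbered so that C1 bears the oxygen to ring B, C2 bears ring D, C3 and C5 bear oxygen, and C4 and C6 bear hydrogen; cyclobutenone 23 forms as a racemate and is consumed in the same flask.

Step 1
Reactants: 1 2,4,6-trimethoxybenzaldehyde
Product: 3 2,4,6-trimethoxyphenol, via 2,4,6-trimethoxyphenyl formate 2 (not isolated)
Conditions: mCPBA (1.1 equiv), CH2Cl2, 0 °C to rt; aq NaHCO3/Na2S2O3 wash; then cat. K2CO3, MeOH, Ar, rt
Reagents that add atoms: mCPBA (3-chloroperoxybenzoic acid), OOC(=O)c1cccc(Cl)c1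
Why: Baeyer–Villiger oxidation in its Dakin-type form: the peracid adds to the formyl group and the electron-rich aryl group migrates to oxygen, and the resulting aryl formate is cleaved at its acyl carbon by methanol under mild base, air being excluded because the phenoxide is easily oxidised.

Step 2
Reactants: 4 1-fluoro-3,5-dimethoxybenzene
Product: 6 2-fluoro-4,6-dimethoxybenzaldehyde, via aryl iminium salt 5 (not isolated)
Conditions: POCl3 (1.2 equiv), DMF, 0 °C to 60 °C; then ice-water, rt; recrystallisation
Reagents that add atoms: N,N-dimethylformamide, CN(C)C=O; water, O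
Why: Vilsmeier–Haack formylation: the chloroiminium ion attacks the ring carbon that is para to one methoxy and ortho to the other (and ortho to the small fluorine) in preference to the more crowded carbon between the two methoxy groups, and recrystallisation removes any 4-fluoro-2,6-dimethoxy isomer, which would otherwise enter the next step with the wrong connectivity.

Step 3
Reactants: 3 2,4,6-trimethoxyphenol; 6 2-fluoro-4,6-dimethoxybenzaldehyde
Product: 7 2,4-dimethoxy-6-(2,4,6-trimethoxyphenoxy)benzaldehyde
Conditions: Cs2CO3 (1.5 equiv), degassed DMSO, 100 °C, Ar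
Reagents that add atoms: none
Why: Nucleophilic aromatic substitution by addition–elimination: the ortho formyl group takes up the negative charge of the Meisenheimer intermediate, both methoxy groups sit meta to the C–F carbon and therefore do not oppose the attack, and fluoride is the preferred leaving group for this mechanism.

Step 4
Reactants: 7 2,4-dimethoxy-6-(2,4,6-trimethoxyphenoxy)benzaldehyde
Product: 9 2,4-dimethoxy-6-(2,4,6-trimethoxyphenoxy)phenol, via aryl formate 8 (not isolated)
Conditions: mCPBA (1.1 equiv), CH2Cl2, 0 °C to rt; aq NaHCO3/Na2S2O3 wash; then cat. K2CO3, MeOH, Ar, rt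
Reagents that add atoms: mCPBA (3-chloroperoxybenzoic acid), OOC(=O)c1cccc(Cl)c1
Why: Baeyer–Villiger (Dakin-type) oxidation as in step 1: the aldehyde carbon carries an aryl group with ortho and para oxygen donors, so aryl migration is fast and should outrun oxidation of the methoxyarenes, and methanolysis of the formate should give the phenol whose hydroxyl is flanked by the ring A ether and a methoxy group.

Step 5
Reactants: 9 2,4-dimethoxy-6-(2,4,6-trimethoxyphenoxy)phenol; 10 trichloroethylene
Product: 12 2-[(E)-1,2-dichloroethenyloxy]-1,5-dimethoxy-3-(2,4,6-trimethoxyphenoxy)benzene, via dichloroacetylene 11 (not isolated)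
Conditions: K2CO3 (2 equiv), DMF, 70 °C
Reagents that add atoms: none
Why: Base-mediated vinylation: K2CO3 eliminates HCl from trichloroethylene to dichloroacetylene, the phenoxide adds to it and protonation occurs anti, which is the established way to aryl (E)-1,2-dichlorovinyl ethers and tolerates ortho substituents because the electrophile is a slim, linear alkyne.

Step 6
Reactants: 12 2-[(E)-1,2-dichloroethenyloxy]-1,5-dimethoxy-3-(2,4,6-trimethoxyphenoxy)benzene; 13 2-iodo-1,3,5-trimethoxybenzene
Product: 17 1,5-dimethoxy-2-[(2,4,6-trimethoxyphenyl)ethynyloxy]-3-(2,4,6-trimethoxyphenoxy)benzene, via chloroethynyl ether 14 (not isolated), via lithium aryloxyacetylide 15 (not isolated), via aryloxyethynylzinc chloride 16 (not isolated)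
Conditions: n-BuLi (2.1 equiv), THF, −78 °C; ZnCl2 (1.3 equiv), −78 °C to rt; then 13, Pd2(dba)3 (2.5 mol%), XPhos (10 mol%), 50 °C; chromatography on Et3N-deactivated silica
Reagents that add atoms: none
Why: One-pot ynol ether synthesis followed by Negishi coupling: the first equivalent of n-BuLi eliminates HCl, the second exchanges the alkynyl chlorine for lithium, ZnCl2 gives the alkynylzinc chloride (so that no alkyllithium remains when the iodide is added), and zerovalent palladium carrying the bulky biarylphosphine inserts into the C–I bond flanked by two methoxy groups and forms the sp–sp2 bond.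

Step 7
Reactants: 18 ethoxyacetylene; 19 acetyl chloride
Product: 21 3-ethoxycyclobut-2-en-1-one, via ketene 20 (not isolated)
Conditions: Et3N (1.1 equiv, slow addition), CH2Cl2, 0 °C to rt; filtration; chromatography
Reagents that add atoms: none
Why: (2+2) cycloaddition of a ketene with an alkoxyalkyne: Et3N dehydrochlorinates acetyl chloride to ketene, whose carbonyl carbon is attacked by the nucleophilic terminal carbon of ethoxyacetylene, so the ethoxy group ends up at C3 of the cyclobutenone.

Step 8
Reactants: 17 1,5-dimethoxy-2-[(2,4,6-trimethoxyphenyl)ethynyloxy]-3-(2,4,6-trimethoxyphenoxy)benzene; 21 3-ethoxycyclobut-2-en-1-one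
Product: 26 5-ethoxy-3-[2,4-dimethoxy-6-(2,4,6-trimethoxyphenoxy)phenoxy]-2-(2,4,6-trimethoxyphenyl)phenol, via vinylketene 22 (not isolated), via 4-vinylcyclobutenone 23 (not isolated), via dienylketene 24 (not isolated), via cyclohexa-2,4-dienone 25 (not isolated)
Conditions: 21 (2.5 equiv, syringe-pump addition), toluene, 110 °C, Ar; then KOH, MeOH, rt (work-up)
Reagents that add atoms: none
Why: Heating opens 21 by four-electron conrotatory ring opening to vinylketene 22, whose ketene C=C adds across the ynol ether in a (2+2) cycloaddition (ketene carbonyl carbon to the ring D-bearing alkyne carbon) to give 23; this reopens to dienylketene 24, which closes by six-electron disrotatory electrocyclization to dienone 25 and tautomerizes to the phenol. The closest known reaction type is the Danheiser benzannulation of cyclobutenones with alkoxy- and siloxyalkynes, applied here to an aryloxyalkyne that cannot fragment by a retro-ene path because its oxygen substituent has no β-hydrogen. Ring C is the only ring closed, first as the four-membered ring of 23 by (2+2) cycloaddition (bonds C2–C3 and C1–C6) and finally as the six-membered ring by 6π electrocyclization (bond C3–C4, the bond broken when 21 opened). No stereocentre is created in 26: the single stereocentre of racemic 23 is lost on ring opening, and the ring C–ring D axis is not stereogenic because ring D is symmetric. The step needs one orientation in the cycloaddition, and the ether oxygen on C1 should set it: the two ortho substituents twist the O–C(sp) bond out of the ring B plane, so the oxygen lone pair feeds the alkyne and makes C2 the nucleophilic terminus despite the opposing donor effect of ring D, which places ring D ortho to the new hydroxyl, the ring B ether next to it and ethoxy meta to both oxygens. The rod-like alkyne keeps rings B and D away from the forming bonds, slow addition of 21 limits ketene self-reaction, and methanolic KOH cleaves any ester formed from 26 and surplus 22.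

Step 9
Reactants: 26 5-ethoxy-3-[2,4-dimethoxy-6-(2,4,6-trimethoxyphenoxy)phenoxy]-2-(2,4,6-trimethoxyphenyl)phenol
Product: 27 target
Conditions: BBr3 (25 equiv, 1 M in CH2Cl2), CH2Cl2, −78 °C to rt; then ice-water; Sephadex LH-20 or reversed-phase purification under Ar
Reagents that add atoms: none
Why: Lewis acid ether cleavage: BBr3 coordinates each alkyl aryl ether oxygen and bromide removes the methyl or ethyl group by attack at the sp3 carbon, whereas the diaryl ethers and the biaryl bond offer no such carbon and survive, and hydrolysis of the aryl borates releases the ten hydroxyls.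

Compound list
1 | 2,4,6-trimethoxybenzaldehyde | COc1cc(OC)c(C=O)c(OC)c1 | starting material
2 | 2,4,6-trimethoxyphenyl formate | COc1cc(OC)c(OC=O)c(OC)c1 | intermediate
3 | 2,4,6-trimethoxyphenol | COc1cc(OC)c(O)c(OC)c1 | intermediate
4 | 1-fluoro-3,5-dimethoxybenzene | COc1cc(F)cc(OC)c1 | starting material
5 | (2-fluoro-4,6-dimethoxybenzylidene)dimethylammonium dichlorophosphate | COc1cc(F)c(C=[N+](C)C)c(OC)c1.[O-]P(=O)(Cl)Cl | intermediate
6 | 2-fluoro-4,6-dimethoxybenzaldehyde | COc1cc(F)c(C=O)c(OC)c1 | intermediate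
7 | 2,4-dimethoxy-6-(2,4,6-trimethoxyphenoxy)benzaldehyde | COc1cc(OC)c(Oc2cc(OC)cc(OC)c2C=O)c(OC)c1 | intermediate
8 | 2,4-dimethoxy-6-(2,4,6-trimethoxyphenoxy)phenyl formate | COc1cc(OC)c(Oc2cc(OC)cc(OC)c2OC=O)c(OC)c1 | intermediate
9 | 2,4-dimethoxy-6-(2,4,6-trimethoxyphenoxy)phenol | COc1cc(OC)c(Oc2cc(OC)cc(OC)c2O)c(OC)c1 | intermediate
10 | trichloroethylene | ClC=C(Cl)Cl | starting material
11 | dichloroacetylene | ClC#CCl | intermediate
12 | 2-[(E)-1,2-dichloroethenyloxy]-1,5-dimethoxy-3-(2,4,6-trimethoxyphenoxy)benzene | COc1cc(OC)c(Oc2cc(OC)cc(OC)c2O/C(Cl)=C\Cl)c(OC)c1 | intermediate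
13 | 2-iodo-1,3,5-trimethoxybenzene | COc1cc(OC)c(I)c(OC)c1 | starting material
14 | 2-(chloroethynyloxy)-1,5-dimethoxy-3-(2,4,6-trimethoxyphenoxy)benzene | COc1cc(OC)c(Oc2cc(OC)cc(OC)c2OC#CCl)c(OC)c1 | intermediate
15 | lithium [2,4-dimethoxy-6-(2,4,6-trimethoxyphenoxy)phenoxy]acetylide | COc1cc(OC)c(Oc2cc(OC)cc(OC)c2OC#C[Li])c(OC)c1 | intermediate
16 | {[2,4-dimethoxy-6-(2,4,6-trimethoxyphenoxy)phenoxy]ethynyl}zinc chloride | COc1cc(OC)c(Oc2cc(OC)cc(OC)c2OC#C[Zn]Cl)c(OC)c1 | intermediate
17 | 1,5-dimethoxy-2-[(2,4,6-trimethoxyphenyl)ethynyloxy]-3-(2,4,6-trimethoxyphenoxy)benzene | COc1cc(OC)c(Oc2cc(OC)cc(OC)c2OC#Cc2c(OC)cc(OC)cc2OC)c(OC)c1 | intermediate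
18 | ethoxyacetylene | CCOC#C | starting material
19 | acetyl chloride | CC(Cl)=O | starting material
20 | ketene | C=C=O | intermediate
21 | 3-ethoxycyclobut-2-en-1-one | CCOC1=CC(=O)C1 | intermediate
22 | 3-ethoxybuta-1,3-dien-1-one (vinylketene) | C=C(OCC)C=C=O | intermediate
23 | racemic 4-(1-ethoxyethenyl)-3-[2,4-dimethoxy-6-(2,4,6-trimethoxyphenoxy)phenoxy]-2-(2,4,6-trimethoxyphenyl)cyclobut-2-en-1-one | O=C1C(c2c(OC)cc(OC)cc2OC)=C(Oc2c(OC)cc(OC)cc2Oc2c(OC)cc(OC)cc2OC)C1C(=C)OCC | intermediate
24 | (3E)-5-ethoxy-3-[2,4-dimethoxy-6-(2,4,6-trimethoxyphenoxy)phenoxy]-2-(2,4,6-trimethoxyphenyl)hexa-1,3,5-trien-1-one (dienylketene) | C=C(OCC)/C=C(Oc2c(OC)cc(OC)cc2Oc2c(OC)cc(OC)cc2OC)\C(c2c(OC)cc(OC)cc2OC)=C=O | intermediate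
25 | 5-ethoxy-3-[2,4-dimethoxy-6-(2,4,6-trimethoxyphenoxy)phenoxy]-2-(2,4,6-trimethoxyphenyl)cyclohexa-2,4-dien-1-one | O=C1CC(OCC)=CC(Oc2c(OC)cc(OC)cc2Oc3c(OC)cc(OC)cc3OC)=C1c4c(OC)cc(OC)cc4OC | intermediate
26 | 5-ethoxy-3-[2,4-dimethoxy-6-(2,4,6-trimethoxyphenoxy)phenoxy]-2-(2,4,6-trimethoxyphenyl)phenol | COc1cc(OC)c(Oc2cc(OC)cc(OC)c2Oc2cc(OCC)cc(O)c2-c2c(OC)cc(OC)cc2OC)c(OC)c1 | intermediate
27 | target | Oc1cc(O)c(Oc2cc(O)cc(O)c2Oc2cc(O)cc(O)c2-c2c(O)cc(O)cc2O)c(O)c1 | target

Total step count: 9 steps. Longest linear sequence: 7 steps (steps 1, 3, 4, 5, 6, 8, 9; the branch through step 2 is equally long).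

Steps most likely to fail

1. Step 8 (benzannulation). The vinylketene may be consumed by self-condensation faster than the shielded, aryl-conjugated ynol ether captures it. The cycloaddition may also run with the opposite orientation if the donor ring D overrides the oxygen, or the vinylcyclobutenone may not reopen at a temperature the alkyne tolerates. Fallback, setting out from phenol 9 and fluoroaldehyde 6 and rejoining the route at 27: ring C is attached as a preformed arene. SNAr of the phenoxide of 9 on 6 (Cs2CO3, DMSO, 110 °C) should give 2-[2,4-dimethoxy-6-(2,4,6-trimethoxyphenoxy)phenoxy]-4,6-dimethoxybenzaldehyde F1. Baeyer–Villiger oxidation with mCPBA leads to 2-[2,4-dimethoxy-6-(2,4,6-trimethoxyphenoxy)phenoxy]-4,6-dimethoxyphenyl formate F2, and methanolysis to 2-[2,4-dimethoxy-6-(2,4,6-trimethoxyphenoxy)phenoxy]-4,6-dimethoxyphenol F3. Tf2O and pyridine convert it into 2-[2,4-dimethoxy-6-(2,4,6-trimethoxyphenoxy)phenoxy]-4,6-dimethoxyphenyl trifluoromethanesulfonate F4. Suzuki–Miyaura coupling of F4 with 2,4,6-trimethoxyphenylboronic acid F5 (Pd(OAc)2, SPhos, K3PO4, toluene, 100 °C) should give 1,5-dimethoxy-3-[2,4-dimethoxy-6-(2,4,6-trimethoxyphenoxy)phenoxy]-2-(2,4,6-trimethoxyphenyl)benzene F6. BBr3 then cleaves all ten methyl ethers to 27.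

2. Step 6 (alkyne assembly). Cross-coupling at the doubly ortho-substituted, electron-rich iodide may be slow enough for the alkynylzinc to decompose or homocouple. n-BuLi may also metalate ring positions between two oxygens, and the ynol ether may hydrate during isolation. Fallback, setting out from aldehyde 1 and phenol 9 and rejoining the route at 17: the alkyne is built from the ring D end. Ramirez dibromo-olefination of 1 (CBr4, PPh3, CH2Cl2, 0 °C) gives 2-(2,2-dibromoethenyl)-1,3,5-trimethoxybenzene F7. Copper-catalysed C–O coupling of F7 with 9 (CuI, 2,2'-bipyridine, K3PO4, toluene, 110 °C) replaces the bromine trans to the aryl group and should give 2-[(Z)-1-bromo-2-(2,4,6-trimethoxyphenyl)ethenyloxy]-1,5-dimethoxy-3-(2,4,6-trimethoxyphenoxy)benzene F8. t-BuOK in THF at rt then eliminates HBr to 17.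

3. Step 9 (global dealkylation). Cleavage may stall once partly dealkylated borate aggregates leave solution, the ethyl ether being the slowest, and the free decaphenol may be lost by air oxidation during chromatography. Fallback, setting out from 26 and rejoining the route at 27: the target is reached through a stable, chromatographable derivative. The crude BBr3 product is acetylated without purification (Ac2O, pyridine, DMAP) to the target's decaacetate F9 and purified on silica, where under-dealkylated acetates are separated and returned to BBr3. Non-oxidative acidic methanolysis (HCl in degassed MeOH, rt) and evaporation then release 27.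

Further compounds
F1 | step 8 | 2-[2,4-dimethoxy-6-(2,4,6-trimethoxyphenoxy)phenoxy]-4,6-dimethoxybenzaldehyde | COc1cc(OC)c(Oc2cc(OC)cc(OC)c2Oc2cc(OC)cc(OC)c2C=O)c(OC)c1
F2 | step 8 | 2-[2,4-dimethoxy-6-(2,4,6-trimethoxyphenoxy)phenoxy]-4,6-dimethoxyphenyl formate | COc1cc(OC)c(Oc2cc(OC)cc(OC)c2Oc2cc(OC)cc(OC)c2OC=O)c(OC)c1
F3 | step 8 | 2-[2,4-dimethoxy-6-(2,4,6-trimethoxyphenoxy)phenoxy]-4,6-dimethoxyphenol | COc1cc(OC)c(Oc2cc(OC)cc(OC)c2Oc2cc(OC)cc(OC)c2O)c(OC)c1
F4 | step 8 | 2-[2,4-dimethoxy-6-(2,4,6-trimethoxyphenoxy)phenoxy]-4,6-dimethoxyphenyl trifluoromethanesulfonate | COc1cc(OC)c(Oc2cc(OC)cc(OC)c2Oc2cc(OC)cc(OC)c2OS(=O)(=O)C(F)(F)F)c(OC)c1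
F5 | step 8 | 2,4,6-trimethoxyphenylboronic acid | COc1cc(OC)c(B(O)O)c(OC)c1
F6 | step 8 | 1,5-dimethoxy-3-[2,4-dimethoxy-6-(2,4,6-trimethoxyphenoxy)phenoxy]-2-(2,4,6-trimethoxyphenyl)benzene | COc1cc(OC)c(Oc2cc(OC)cc(OC)c2Oc2cc(OC)cc(OC)c2-c2c(OC)cc(OC)cc2OC)c(OC)c1
F7 | step 6 | 2-(2,2-dibromoethenyl)-1,3,5-trimethoxybenzene | COc1cc(OC)c(C=C(Br)Br)c(OC)c1
F8 | step 6 | 2-[(Z)-1-bromo-2-(2,4,6-trimethoxyphenyl)ethenyloxy]-1,5-dimethoxy-3-(2,4,6-trimethoxyphenoxy)benzene | COc1cc(OC)c(Oc2cc(OC)cc(OC)c2O/C(Br)=C/c2c(OC)cc(OC)cc2OC)c(OC)c1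
F9 | step 9 | decaacetate of the target | CC(=O)Oc1cc(OC(C)=O)c(Oc2cc(OC(C)=O)cc(OC(C)=O)c2Oc2cc(OC(C)=O)cc(OC(C)=O)c2-c2c(OC(C)=O)cc(OC(C)=O)cc2OC(C)=O)c(OC(C)=O)c1
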